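## Retrosynthetic overview

1. The last operation only frees the benzofuran 6-OH from its silyl ether.
2. The benzofuran ring is formed last, by an oxa-Fischer-type [3,3]-sigmatropic shift of an O-aryl ketoxime ether (C3–C3a bond), then O1–C2 closure and loss of NH3. The partners are an 8-acetylflavan and an aryloxyamine.
3. The aryloxyamine comes from 3-methoxy-2-methylphenol by silylation, meta C–H borylation/oxidation and O-amination.
4. The chroman ring is formed first, on 2′,6′-dihydroxy-4′-methoxyacetophenone: O1–C2 by Mitsunobu inversion of bought (R)-3-chloro-1-phenylpropan-1-ol (the only stereocentre), then C4–C4a by intramolecular phenoxide C-alkylation.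
5. Ring order: chroman heterocycle, then furan ring; all three benzene rings are bought.

Assumption: compounds 1, 2 and 5 are taken as commercial; the C=N geometry of 10 and the configuration at the transient aminal carbon of 11 are left undefined because both disappear on aromatisation.

## Route

Step 1
Reactants: 1 1-(2,6-dihydroxy-4-methoxyphenyl)ethan-1-one; 2 (R)-3-chloro-1-phenylpropan-1-ol
Product: 3 1-{2-[(1S)-3-chloro-1-phenylpropoxy]-6-hydroxy-4-methoxyphenyl}ethan-1-one
Conditions: PPh3, DIAD, THF, 0 °C → rt (1.3 equiv of 1)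
Reagents that add atoms: none
Why: Mitsunobu etherification of one of the two equivalent phenols proceeds by SN2 inversion at the benzylic carbinol, turning the bought (R)-centre into the (S)-aryl ether that becomes C2 of the flavan, while the primary chloride is inert.

Step 2
Reactants: 3 1-{2-[(1S)-3-chloro-1-phenylpropoxy]-6-hydroxy-4-methoxyphenyl}ethan-1-one
Product: 4 (S)-1-(7-hydroxy-5-methoxy-2-phenylchroman-8-yl)ethan-1-one
Conditions: Cs2CO3 (1.5 equiv), TBAI (10 mol %), DMF (0.01 M), 80 °C
Reagents that add atoms: none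
Why: Intramolecular para-C-alkylation of the phenoxide (Ar2⁻-6 participation) closes the chroman at the only CH the tether can reach (para to O⁻, flanked by two alkoxy donors) and re-aromatises, with intermolecular O-alkylation suppressed by dilution and the stereocentre untouched.

Step 3
Reactants: 5 3-methoxy-2-methylphenol
Product: 6 triisopropyl(3-methoxy-2-methylphenoxy)silane
Conditions: TIPSCl, imidazole, DMF, rt
Reagents that add atoms: triisopropylsilyl chloride, CC(C)[Si](Cl)(C(C)C)C(C)C
Why: Standard silyl ether formation gives a bulky, C–H-borylation-compatible protecting group that later also serves as the steric control element.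

Step 4
Reactants: 6 triisopropyl(3-methoxy-2-methylphenoxy)silane
Product: 8 3-methoxy-4-methyl-5-[(triisopropylsilyl)oxy]phenol, via aryl pinacol boronate 7 (not isolated)
Conditions: [Ir(OMe)(cod)]2 (1.5 mol %), dtbpy (3 mol %), B2pin2 (1.0 equiv), THF, 80 °C; then Oxone, acetone/H2O, rt, 10 min
Reagents that add atoms: bis(pinacolato)diboron, CC1(C)OB(OC1(C)C)B1OC(C)(C)C(C)(C)O1 (its Bpin group sits only in 7); Oxone (potassium peroxymonosulfate), [K+].[O-]S(=O)(=O)OO (the new phenol oxygen)
Why: Sterically governed Ir-catalysed C–H borylation takes the only ring C–H without an ortho substituent (meta to both oxygens, para to methyl), and ipso-oxidation of the C–B bond gives the phenol in one pot.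

Step 5
Reactants: 8 3-methoxy-4-methyl-5-[(triisopropylsilyl)oxy]phenol
Product: 9 O-{3-methoxy-4-methyl-5-[(triisopropylsilyl)oxy]phenyl}hydroxylamine
Conditions: t-BuOK (1.0 equiv), DMF, 0 °C; then O-(2,4-dinitrophenyl)hydroxylamine, 0 °C → rt
Reagents that add atoms: O-(2,4-dinitrophenyl)hydroxylamine, NOc1ccc(cc1[N+](=O)[O-])[N+](=O)[O-]
Why: Electrophilic amination of the unhindered, electron-rich phenoxide (SN2 at nitrogen with 2,4-dinitrophenoxide as leaving group) gives the aryloxyamine.

Step 6
Reactants: 4 (S)-1-(7-hydroxy-5-methoxy-2-phenylchroman-8-yl)ethan-1-one; 9 O-{3-methoxy-4-methyl-5-[(triisopropylsilyl)oxy]phenyl}hydroxylamine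
Product: 12 (S)-5-methoxy-8-{4-methoxy-5-methyl-6-[(triisopropylsilyl)oxy]benzofuran-2-yl}-2-phenylchroman-7-ol, via O-aryl ketoxime ether 10 (not isolated), via 2-amino-2,3-dihydrobenzofuran 11 (not isolated)
Conditions: MsOH (2 equiv), THF, 60 °C (1.2 equiv of 9)
Reagents that add atoms: none
Why: Acid-catalysed condensation gives the O-aryl ketoxime ether, whose ene-hydroxylamine tautomer undergoes the oxa-Fischer-type [3,3]-sigmatropic rearrangement (N–O broken, C3–C3a made at the ortho carbon next to OMe, since the other ortho carbon is shielded by the TIPS group that the 4-methyl pushes toward it), followed by phenol-to-imine ring closure and loss of ammonia; the chroman stereocentre is not involved.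

Step 7
Reactants: 12 (S)-5-methoxy-8-{4-methoxy-5-methyl-6-[(triisopropylsilyl)oxy]benzofuran-2-yl}-2-phenylchroman-7-ol
Product: 13 (S)-8-(6-hydroxy-4-methoxy-5-methylbenzofuran-2-yl)-5-methoxy-2-phenylchroman-7-ol
Conditions: TBAF, AcOH, THF, 0 °C
Reagents that add atoms: none
Why: Fluoride-mediated cleavage of the aryl silyl ether, buffered with acetic acid to keep the electron-rich phenols from oxidising, releases the target without touching the methyl ethers or the benzylic ether stereocentre.

## Compound list

1 | 1-(2,6-dihydroxy-4-methoxyphenyl)ethan-1-one (2′,6′-dihydroxy-4′-methoxyacetophenone) | CC(=O)c1c(O)cc(OC)cc1O | starting material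
2 | (R)-3-chloro-1-phenylpropan-1-ol | O[C@H](CCCl)c1ccccc1 | starting material
3 | 1-{2-[(1S)-3-chloro-1-phenylpropoxy]-6-hydroxy-4-methoxyphenyl}ethan-1-one | CC(=O)c1c(O)cc(OC)cc1O[C@@H](CCCl)c1ccccc1 | intermediate
4 | (S)-1-(7-hydroxy-5-methoxy-2-phenylchroman-8-yl)ethan-1-one | CC(=O)c1c(O)cc(OC)c2CC[C@@H](c3ccccc3)Oc12 | intermediate
5 | 3-methoxy-2-methylphenol | COc1cccc(O)c1C | starting material
6 | triisopropyl(3-methoxy-2-methylphenoxy)silane | COc1cccc(O[Si](C(C)C)(C(C)C)C(C)C)c1C | intermediate
7 | 2-{3-methoxy-4-methyl-5-[(triisopropylsilyl)oxy]phenyl}-4,4,5,5-tetramethyl-1,3,2-dioxaborolane (not isolated) | COc1cc(B2OC(C)(C)C(C)(C)O2)cc(O[Si](C(C)C)(C(C)C)C(C)C)c1C | intermediate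
8 | 3-methoxy-4-methyl-5-[(triisopropylsilyl)oxy]phenol | COc1cc(O)cc(O[Si](C(C)C)(C(C)C)C(C)C)c1C | intermediate
9 | O-{3-methoxy-4-methyl-5-[(triisopropylsilyl)oxy]phenyl}hydroxylamine | COc1cc(ON)cc(O[Si](C(C)C)(C(C)C)C(C)C)c1C | intermediate
10 | (S)-1-(7-hydroxy-5-methoxy-2-phenylchroman-8-yl)ethan-1-one O-{3-methoxy-4-methyl-5-[(triisopropylsilyl)oxy]phenyl} oxime, C=N geometry undefined (not isolated) | CC(=NOc1cc(OC)c(C)c(O[Si](C(C)C)(C(C)C)C(C)C)c1)c1c(O)cc(OC)c2CC[C@@H](c3ccccc3)Oc12 | intermediate
11 | (2S)-8-{2-amino-4-methoxy-5-methyl-6-[(triisopropylsilyl)oxy]-2,3-dihydrobenzofuran-2-yl}-5-methoxy-2-phenylchroman-7-ol, aminal carbon undefined (not isolated) | NC1(c2c(O)cc(OC)c3CC[C@@H](c4ccccc4)Oc23)Cc2c(OC)c(C)c(O[Si](C(C)C)(C(C)C)C(C)C)cc2O1 | intermediate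
12 | (S)-5-methoxy-8-{4-methoxy-5-methyl-6-[(triisopropylsilyl)oxy]benzofuran-2-yl}-2-phenylchroman-7-ol | COc1cc(O)c(-c2cc3c(OC)c(C)c(O[Si](C(C)C)(C(C)C)C(C)C)cc3o2)c2c1CC[C@@H](c1ccccc1)O2 | intermediate
13 | (S)-8-(6-hydroxy-4-methoxy-5-methylbenzofuran-2-yl)-5-methoxy-2-phenylchroman-7-ol | COc1cc(O)c(-c2cc3c(OC)c(C)c(O)cc3o2)c2c1CC[C@@H](c1ccccc1)O2 | target

## Step count and risks

Total step count: 7 (convergent). Longest linear sequence: 5 steps (5 → 6 → 8 → 9 → 12 → 13); the flavan branch is 2 steps before the union.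

The three steps most likely to fail:

**Step 2.** C-alkylation of a chelated, acyl-deactivated phenoxide by an unactivated primary halide may be slow, and oligomeric O-alkylation may take over. The fallback reverses the order of bond formation; it sets out from 1 and comes back to the route at 4. Compound 1 is iodinated (NIS, MeCN, 0 °C) to 1-(2,6-dihydroxy-3-iodo-4-methoxyphenyl)ethan-1-one F1. Commercial (R)-1-phenylprop-2-en-1-ol (O[C@H](C=C)c1ccccc1) is hydroborated with 9-BBN (2.2 equiv, THF) to 9-{(3R)-3-[(9-borabicyclo[3.3.1]nonan-9-yl)oxy]-3-phenylpropyl}-9-borabicyclo[3.3.1]nonane F2. F2 is joined to F1 by B-alkyl Suzuki–Miyaura coupling (Pd(dppf)Cl2, K3PO4, DMF/H2O, 60 °C) to give 1-{2,6-dihydroxy-3-[(3R)-3-hydroxy-3-phenylpropyl]-4-methoxyphenyl}ethan-1-one F3. Intramolecular Mitsunobu reaction (PPh3, DIAD, THF) then closes the chroman through the neighbouring phenol with inversion, giving 4 with the same (S)-configuration.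

**Step 5.** O-amination of phenoxides is moderate-yielding and the electron-rich aryloxyamine is labile. The fallback builds the Ar–O–N bond by copper coupling; it sets out from boronate 7 (isolated by leaving out the Oxone treatment) and comes back at 9. Compound 7 is coupled with N-hydroxyphthalimide under Chan–Lam conditions (Cu(OAc)2, pyridine, 4 Å MS, 1,2-dichloroethane, air, rt) to 2-{3-methoxy-4-methyl-5-[(triisopropylsilyl)oxy]phenoxy}isoindoline-1,3-dione F4. The phthaloyl group is then removed with hydrazine hydrate (CH2Cl2/MeOH, 0 °C) to give 9.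

**Step 6.** Three things can go wrong:
- The two ortho carbons of the aryloxy ring differ only in their neighbour (OMe versus OTIPS), so the wrong benzofuran regioisomer may form. The steric preference is a reasoned expectation, not a demonstrated one.
- The di-ortho-substituted ketone may condense slowly.
- Warm acid could erode the benzylic ether stereocentre or the silyl ether; the enantiomeric purity of 12 should be checked by chiral HPLC.

The fallback assembles the oxime ether by O-arylation and runs the same [3,3] shift under non-acidic acylative activation at low temperature, where steric discrimination is higher. It sets out from 4 and boronate 7 and comes back at 12. Compound 4 is converted (NH2OH·HCl, pyridine, EtOH, 70 °C) into (S)-1-(7-hydroxy-5-methoxy-2-phenylchroman-8-yl)ethan-1-one oxime F5, whose phenol is held in an O–H···N hydrogen bond. The oxime oxygen is arylated with 7 (Cu(OAc)2, pyridine, 4 Å MS, 1,2-dichloroethane, air) to give oxime ether 10 as an isolated compound. Compound 10 is treated with trifluoroacetyl triflate and DMAP (CH2Cl2, 0 °C → rt; NaHCO3/MeOH work-up), which N-acylates it, triggers the rearrangement and cyclisation, and gives 12.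

## Further compounds

F1 | step 2 | 1-(2,6-dihydroxy-3-iodo-4-methoxyphenyl)ethan-1-one | CC(=O)c1c(O)cc(OC)c(I)c1O
F2 | step 2 | 9-{(3R)-3-[(9-borabicyclo[3.3.1]nonan-9-yl)oxy]-3-phenylpropyl}-9-borabicyclo[3.3.1]nonane | B1(O[C@H](CCB2C3CCCC2CCC3)c2ccccc2)C2CCCC1CCC2
F3 | step 2 | 1-{2,6-dihydroxy-3-[(3R)-3-hydroxy-3-phenylpropyl]-4-methoxyphenyl}ethan-1-one | CC(=O)c1c(O)cc(OC)c(CC[C@@H](O)c2ccccc2)c1O
F4 | step 5 | 2-{3-methoxy-4-methyl-5-[(triisopropylsilyl)oxy]phenoxy}isoindoline-1,3-dione | COc1cc(ON2C(=O)c3ccccc3C2=O)cc(O[Si](C(C)C)(C(C)C)C(C)C)c1C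
F5 | step 6 | (S)-1-(7-hydroxy-5-methoxy-2-phenylchroman-8-yl)ethan-1-one oxime | CC(=NO)c1c(O)cc(OC)c2CC[C@@H](c3ccccc3)Oc12
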